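**Retrosynthetic overview**

- Feature: in the oxolane ring, O1 is bonded to two benzylic carbons (C2 and C5), each para to the free OH of a 4-hydroxy-3,5-dimethoxyphenyl ring; with cis methyls on C3/C4 and each aryl trans to its neighbouring methyl, the molecule is meso.
- Disconnection A (last): C2–O1 and C5–O1 are cut to water plus an acyclic bis-para-quinone methide, the two-electron oxidation product of a meso 1,2-diaryl-3,4-dimethylcyclobutane whose C1–C2 bond stands where the ring oxygen will be.
- Disconnection B: the methyls derive from ester carbons (via CH2OH), and the cyclobutane from a head-to-head (2+2) photodimerization of two (E)-4-O-benzylsinapate arms held side by side on 1,8-dihydroxynaphthalene.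
- Disconnection C: the sinapic acid comes from syringaldehyde and malonic acid.
- Ring order: aromatic rings bought; cyclobutane closed in step 4 (inside a temporary nine-membered dilactone, removed in step 5); cyclobutane opened and oxolane closed in one flask in step 9.

Key step: step 9

Remark on the chemistry: the target is achiral (meso), so the stereodescriptors in all SMILES fix relative configuration only; benzyl bromide, methanesulfonyl chloride and water are treated as reagents and carry no compound number.

**Route**

Step 1
Reactants: 1 syringaldehyde (4-hydroxy-3,5-dimethoxybenzaldehyde)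
Product: 2 4-(benzyloxy)-3,5-dimethoxybenzaldehyde
Conditions: BnBr (1.2 equiv), K2CO3 (1.5 equiv), DMF, 60 °C
Reagents that add atoms: benzyl bromide (BrCc1ccccc1)
Why: Williamson etherification, in which the phenoxide formed by K2CO3 displaces bromide at the benzylic carbon, masking the phenol against the later base, hydride and photochemical steps; no stereocentre is formed.

Step 2
Reactants: 2 4-(benzyloxy)-3,5-dimethoxybenzaldehyde; 3 malonic acid (2.5 equiv)
Product: 5 (E)-3-[4-(benzyloxy)-3,5-dimethoxyphenyl]prop-2-enoic acid, via arylidenemalonic acid 4 (not isolated)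
Conditions: pyridine, piperidine (cat.), 90 °C to reflux; then cold aq. HCl
Reagents that add atoms: none
Why: Knoevenagel–Doebner condensation, in which the aldehyde condenses with malonic acid under amine catalysis and the arylidenemalonic acid 4 loses CO2 in hot pyridine to give the thermodynamically favoured (E)-acid, the benzyl ether being inert.

Step 3
Reactants: 5 (E)-3-[4-(benzyloxy)-3,5-dimethoxyphenyl]prop-2-enoic acid (2.2 equiv); 6 1,8-dihydroxynaphthalene
Product: 7 naphthalene-1,8-diyl bis{(E)-3-[4-(benzyloxy)-3,5-dimethoxyphenyl]prop-2-enoate}
Conditions: DCC (2.4 equiv), DMAP (0.4 equiv), CH2Cl2, 0 °C → rt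
Reagents that add atoms: none
Why: Steglich esterification of both peri hydroxyls (carbodiimide activation, DMAP acyl transfer) should give the diester in which the rigid 1,8-spacing of the naphthalene stacks the two cinnamoyl arms parallel and head to head.

Step 4
Reactants: 7 naphthalene-1,8-diyl bis{(E)-3-[4-(benzyloxy)-3,5-dimethoxyphenyl]prop-2-enoate}
Product: 8 naphthalene-1,8-diyl (1α,2α,3β,4β)-3,4-bis[4-(benzyloxy)-3,5-dimethoxyphenyl]cyclobutane-1,2-dicarboxylate (cyclic diester, meso)
Conditions: hν (350–365 nm), crystalline powder as a thin layer between Pyrex plates, rt, layer remixed periodically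
Reagents that add atoms: none
Why: Intramolecular (2+2) photocycloaddition of the two stacked (E)-alkenes, whose peri attachment keeps the C=C bonds parallel, head to head and within the roughly 4 Å contact distance needed for reaction in the crystal, so that suprafacial addition to both alkenes places the two carbonyl carbons on one face and the two aryls on the other (each aryl trans to its vicinal carbonyl, as fixed by the E geometry), which sets the meso β-truxinate-type ring and with it the cis C3/C4 relationship of the target.

Step 5
Reactants: 8 template-bound cyclobutane diester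
Product: 9 [(1α,2α,3β,4β)-3,4-bis[4-(benzyloxy)-3,5-dimethoxyphenyl]cyclobutane-1,2-diyl]dimethanol (meso)
Conditions: LiAlH4 (4 equiv), THF, 0 °C → rt; then H2O; template 6 recovered by chromatography
Reagents that add atoms: none
Why: Ester reduction by LiAlH4, in which the two aryl esters are activated acyl donors and hydride addition should outrun enolization, so both are reduced to primary alcohols with the ring stereocentres retained, the benzyl ethers untouched and the template released as its diol.

Step 6
Reactants: 9 meso cyclobutane-1,2-dimethanol
Product: 10 [(1α,2α,3β,4β)-3,4-bis[4-(benzyloxy)-3,5-dimethoxyphenyl]cyclobutane-1,2-diyl]bis(methylene) dimethanesulfonate (meso)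
Conditions: MsCl (3 equiv), Et3N (4 equiv), CH2Cl2, −20 → 0 °C
Reagents that add atoms: methanesulfonyl chloride (CS(=O)(=O)Cl)
Why: Sulfonylation of both primary alcohols (through the sulfene from MsCl and Et3N), with excess reagent in the cold so that the second hydroxyl is capped before it can displace the first mesylate to a bicyclic ether; the stereocentres are not involved.

Step 7
Reactants: 10 meso bis-mesylate
Product: 11 (1α,2α,3β,4β)-1,2-bis[4-(benzyloxy)-3,5-dimethoxyphenyl]-3,4-dimethylcyclobutane (meso)
Conditions: LiEt3BH (1 M in THF, 5 equiv), THF, 0 → 40 °C; then H2O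
Reagents that add atoms: none
Why: SN2 reduction of primary sulfonates by LiEt3BH, a strongly nucleophilic hydride donor that attacks the CH2 carbons in a polar two-electron displacement, so that no cyclobutylcarbinyl radical or cation able to open the ring is formed and the four ring stereocentres stay as set in step 4.

Step 8
Reactants: 11 bis-benzyl ether of the dimethylcyclobutane
Product: 12 4,4'-[(1α,2α,3β,4β)-3,4-dimethylcyclobutane-1,2-diyl]bis(2,6-dimethoxyphenol) (meso)
Conditions: H2 (1 atm), 10% Pd/C, EtOAc/MeOH, rt
Reagents that add atoms: none
Why: Catalytic hydrogenolysis of the two benzyl aryl ethers over palladium at ambient pressure frees both phenols, while the cyclobutane C–C bonds and the methoxy groups are expected to persist under these mild conditions.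

Step 9
Reactants: 12 meso 1,2-bis(4-hydroxy-3,5-dimethoxyphenyl)-3,4-dimethylcyclobutane
Product: 15 fragransin B1, via bis-para-quinone methide 13 (not isolated), via hydroxy quinone methide 14 (not isolated)
Conditions: FeCl3·6H2O (2.2 equiv), acetone/H2O (4:1), 0.01 M, 0 °C → rt
Reagents that add atoms: water (O)
Why: Oxidative ring expansion of a 1,2-bis(4-hydroxyaryl)cyclobutane, the known passage from such cyclobutanes through bis-para-quinone methides to 2,5-diaryloxolanes by water capture: trivalent iron takes one electron (with loss of H+) from a syringyl OH, the phenoxyl radical carries spin at the ring carbon para to oxygen, and the adjoining doubly benzylic C1–C2 bond of the cyclobutane undergoes β-scission, which relieves ring strain and cis-aryl eclipsing and leaves one quinone methide plus a 4-hydroxybenzyl radical that a second trivalent iron oxidizes to the second methide (13). Water then adds in 1,6 fashion to one exocyclic methide carbon to give 14, and its new benzylic hydroxyl adds 1,6 to the other methide carbon in a 5-exo-trig oxa-conjugate closure that forms the oxolane ring (O1 joined to C2 and C5) and rearomatizes the second ring. C3 and C4 pass through untouched from step 4, while the new centres C2 and C5 are set under their control: in the envelope-like closure each aryl should take the face opposite its vicinal methyl, which makes the aryls cis and the product meso, so both enantiomers of 14 converge. Because a para-hydroxybenzylic C–O bond re-ionizes to the quinone methide under the HCl released by the oxidation (or a trace of added TsOH), any cis aryl/methyl epimer should drain to the trans,cis,trans isomer, expected to be the most stable of the cis-dimethyl series. The step needs cleavage of one ring bond only, O-capture instead of tautomerization to a styrene or aryl C-attack, and no phenol coupling; the substrate secures these because C1–C2 is the only bond flanked by both aryls, water is in large excess under weakly acidic conditions with a fast five-membered closure, and both positions ortho to each phenol oxygen carry methoxy groups.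

**Compound list**

1 | syringaldehyde (4-hydroxy-3,5-dimethoxybenzaldehyde) | COc1cc(C=O)cc(OC)c1O | starting material
2 | 4-(benzyloxy)-3,5-dimethoxybenzaldehyde | COc1cc(C=O)cc(OC)c1OCc1ccccc1 | intermediate
3 | malonic acid | OC(=O)CC(=O)O | starting material
4 | 2-{[4-(benzyloxy)-3,5-dimethoxyphenyl]methylidene}propanedioic acid (arylidenemalonic acid, not isolated) | COc1cc(C=C(C(=O)O)C(=O)O)cc(OC)c1OCc1ccccc1 | intermediate
5 | (E)-3-[4-(benzyloxy)-3,5-dimethoxyphenyl]prop-2-enoic acid ((E)-4-O-benzylsinapic acid) | COc1cc(/C=C/C(=O)O)cc(OC)c1OCc1ccccc1 | intermediate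
6 | 1,8-dihydroxynaphthalene (naphthalene-1,8-diol, recoverable template) | Oc1cccc2cccc(O)c12 | starting material
7 | naphthalene-1,8-diyl bis{(E)-3-[4-(benzyloxy)-3,5-dimethoxyphenyl]prop-2-enoate} | COc1cc(/C=C/C(=O)Oc2cccc3cccc(OC(=O)/C=C/c4cc(OC)c(OCc5ccccc5)c(OC)c4)c23)cc(OC)c1OCc1ccccc1 | intermediate
8 | naphthalene-1,8-diyl (1α,2α,3β,4β)-3,4-bis[4-(benzyloxy)-3,5-dimethoxyphenyl]cyclobutane-1,2-dicarboxylate (cyclic diester; aryls cis, carboxyls cis, aryl/carboxyl trans; meso) | COc1cc([C@H]2[C@@H](c3cc(OC)c(OCc4ccccc4)c(OC)c3)[C@H](C(=O)Oc3cccc4cccc5c34)[C@@H]2C(=O)O5)cc(OC)c1OCc1ccccc1 | intermediate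
9 | [(1α,2α,3β,4β)-3,4-bis[4-(benzyloxy)-3,5-dimethoxyphenyl]cyclobutane-1,2-diyl]dimethanol (meso) | COc1cc([C@H]2[C@@H](c3cc(OC)c(OCc4ccccc4)c(OC)c3)[C@H](CO)[C@@H]2CO)cc(OC)c1OCc1ccccc1 | intermediate
10 | [(1α,2α,3β,4β)-3,4-bis[4-(benzyloxy)-3,5-dimethoxyphenyl]cyclobutane-1,2-diyl]bis(methylene) dimethanesulfonate (meso) | COc1cc([C@H]2[C@@H](c3cc(OC)c(OCc4ccccc4)c(OC)c3)[C@H](COS(C)(=O)=O)[C@@H]2COS(C)(=O)=O)cc(OC)c1OCc1ccccc1 | intermediate
11 | (1α,2α,3β,4β)-1,2-bis[4-(benzyloxy)-3,5-dimethoxyphenyl]-3,4-dimethylcyclobutane (aryls cis, methyls cis, aryl/methyl trans; meso) | COc1cc([C@H]2[C@@H](c3cc(OC)c(OCc4ccccc4)c(OC)c3)[C@H](C)[C@@H]2C)cc(OC)c1OCc1ccccc1 | intermediate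
12 | 4,4'-[(1α,2α,3β,4β)-3,4-dimethylcyclobutane-1,2-diyl]bis(2,6-dimethoxyphenol) (meso) | COc1cc([C@H]2[C@@H](c3cc(OC)c(O)c(OC)c3)[C@H](C)[C@@H]2C)cc(OC)c1O | intermediate
13 | 4,4'-[(2R,3S)-2,3-dimethylbutane-1,4-diylidene]bis(2,6-dimethoxycyclohexa-2,5-dien-1-one) (meso bis-para-quinone methide, not isolated) | COC1=CC(=C[C@H](C)[C@H](C)C=C2C=C(OC)C(=O)C(OC)=C2)C=C(OC)C1=O | intermediate
14 | 4-[4-hydroxy-4-(4-hydroxy-3,5-dimethoxyphenyl)-2,3-dimethylbutylidene]-2,6-dimethoxycyclohexa-2,5-dien-1-one (racemic, relative configuration as in the SMILES, not isolated) | COc1cc([C@@H](O)[C@@H](C)[C@@H](C)C=C2C=C(OC)C(=O)C(OC)=C2)cc(OC)c1O | intermediate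
15 | fragransin B1, (2S,3S,4R,5R)-2,5-bis(4-hydroxy-3,5-dimethoxyphenyl)-3,4-dimethyloxolane (meso) | COc1cc([C@H]2O[C@@H](c3cc(OC)c(O)c(OC)c3)[C@H](C)[C@@H]2C)cc(OC)c1O | target

**Step count and risks**

Total step count: 9. Longest linear sequence: 9 steps (1 → 15); two molecules of 5 are joined in step 3.

Steps most likely to fail:

1. Step 9. The bis-quinone methide may partition away from water capture, by tautomerization to 4-hydroxystyrenes or by oligomerization, and the two new benzylic centres may form with incomplete diastereocontrol. The fallback sets out from 12 and comes back at 15, and separates oxidation from ring closure. Ag2O (2.5 equiv) in anhydrous MeOH/CH2Cl2 at rt in the dark generates the same methide in a solvent that is itself the nucleophile, so each methide carbon should be capped at once as a methyl ether. This should give the isolable acyclic bis(benzylic methyl ether) 1,4-dimethoxy-2,3-dimethyl-1,4-bis(4-hydroxy-3,5-dimethoxyphenyl)butane F1 (2R,3S core, mixture of benzylic epimers). In a second flask, catalytic TsOH in MeCN/H2O at 40 °C ionizes the para-hydroxybenzyl methyl ethers reversibly, water exchanges for methanol, and acid-catalysed cyclodehydration of this 1,4-diaryl-1,4-diol equivalent should deliver 15 under thermodynamic control. The acid is kept mild to avoid Friedel–Crafts closure onto the aryl ring.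

2. Step 4. The conformers frozen in the crystal may not hold the two C=C bonds parallel and within reach, so that E/Z photoisomerization or photo-Fries cleavage of the aryl esters competes with cycloaddition. The fallback sets out from 5 and comes back at 9, replacing the covalent template by an untemplated crystal-packing approach. Esterification of 5 with 4-nitrophenol (DCC, DMAP, CH2Cl2) gives 4-nitrophenyl (E)-3-[4-(benzyloxy)-3,5-dimethoxyphenyl]prop-2-enoate F2, an activated aryl cinnamate of the kind that can stack head to head in the crystal. Irradiation of its powder (350–365 nm) should give bis(4-nitrophenyl) (1α,2α,3β,4β)-3,4-bis[4-(benzyloxy)-3,5-dimethoxyphenyl]cyclobutane-1,2-dicarboxylate F3. Its configuration would need to be confirmed, since a head-to-tail packing would lead to the truxillate instead. LiBH4 in THF (0 °C → rt) then reduces both activated esters to diol 9, with loss of 4-nitrophenol and without touching the nitro groups before they leave.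

3. Step 7. Hydride may attack sulfur instead of carbon, freeing an alkoxide that closes onto the neighbouring cis CH2OMs group to a 3-oxabicyclo[3.2.0]heptane, and substitution at the β-branched carbon may be slow. The fallback sets out from 10 and comes back at 11, removing the sulfonate before any hydride is used. Finkelstein exchange (NaI, butanone, reflux), in which iodide attacks carbon only, gives (1α,2α,3β,4β)-1,2-bis[4-(benzyloxy)-3,5-dimethoxyphenyl]-3,4-bis(iodomethyl)cyclobutane F4. NaBH4 in DMSO at 50–60 °C then reduces both primary iodides by polar SN2 hydride transfer to give 11, again avoiding radical intermediates.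

**Further compounds**

F1 | step 9 | 1,4-dimethoxy-2,3-dimethyl-1,4-bis(4-hydroxy-3,5-dimethoxyphenyl)butane (2R,3S core, benzylic epimers) | COc1cc(C(OC)[C@H](C)[C@H](C)C(OC)c2cc(OC)c(O)c(OC)c2)cc(OC)c1O
F2 | step 4 | 4-nitrophenyl (E)-3-[4-(benzyloxy)-3,5-dimethoxyphenyl]prop-2-enoate | COc1cc(/C=C/C(=O)Oc2ccc(cc2)[N+](=O)[O-])cc(OC)c1OCc1ccccc1
F3 | step 4 | bis(4-nitrophenyl) (1α,2α,3β,4β)-3,4-bis[4-(benzyloxy)-3,5-dimethoxyphenyl]cyclobutane-1,2-dicarboxylate | COc1cc([C@H]2[C@@H](c3cc(OC)c(OCc4ccccc4)c(OC)c3)[C@H](C(=O)Oc5ccc(cc5)[N+](=O)[O-])[C@@H]2C(=O)Oc6ccc(cc6)[N+](=O)[O-])cc(OC)c1OCc1ccccc1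
F4 | step 7 | (1α,2α,3β,4β)-1,2-bis[4-(benzyloxy)-3,5-dimethoxyphenyl]-3,4-bis(iodomethyl)cyclobutane | COc1cc([C@H]2[C@@H](c3cc(OC)c(OCc4ccccc4)c(OC)c3)[C@H](CI)[C@@H]2CI)cc(OC)c1OCc1ccccc1
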